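The route rests on reading the 1H-isochromen-8-one core as the cycloisomer of an open chain. The pyran (O2, C1, C8a, C4a, C4, C3) is the valence tautomer of a dienone whose exocyclic C8a=C1 methylene and Z-configured C4a=C4 enone sit on the carbocycle (C4a, C5, C6, C7, C8, C8a); that dienone is the enyne cycloisomer of a vinyl ketone tethered to an ynone. In one operation a palladium hydride closes C4a–C8a and light-driven oxa-6π closure makes O2–C1. The precursor 16 is an acyclic vinyl ketone–propenyl ynone held by the cis-acetonide of the (6R,7R)-diol from 2-C-methyl-D-erythronolactone; the orsellinate is attached to C7–OH last.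

Key step: step 12

Remark: isochromene numbering (C1, O2, C3, C4, C4a, C5, C6, C7, C8, C8a) is used for the corresponding atoms of every intermediate. The carbinol carbons C8 (in 5, 6, 7, 12, 14, 15) and C3 (in 10, 11, 13, 14, 15) are carried as epimer mixtures, which is harmless because both become ketones in step 11.

Step 1
Reactants: 1 2-C-methyl-D-erythrono-1,4-lactone
Product: 2 2,3-O-isopropylidene-2-C-methyl-D-erythrono-1,4-lactone (cis-fused dioxolane)
Conditions: Me2C(OMe)2, TsOH·H2O (cat.), acetone, rt
Reagents that add atoms: 2,2-dimethoxypropane, COC(C)(C)OC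
Why: Acid-catalysed ketal exchange (acetonide formation) on the cis-2,3-diol touches no stereocenter, so C6 and C7 of the target are taken unchanged from the chiral pool.

Step 2
Reactants: 2 2,3-O-isopropylidene-2-C-methyl-D-erythrono-1,4-lactone
Product: 3 2,3-O-isopropylidene-2-C-methyl-D-erythrofuranose (lactol, anomer mixture)
Conditions: i-Bu2AlH (1.1 equiv), CH2Cl2, −78 °C
Reagents that add atoms: none
Why: Partial reduction of a γ-lactone with i-Bu2AlH stops at the lactol because the tetrahedral aluminate survives at −78 °C.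

Step 3
Reactants: 3 2,3-O-isopropylidene-2-C-methyl-D-erythrofuranose; 4 vinylmagnesium bromide
Product: 5 vinyl carbinol diol, 1-[5-(hydroxymethyl)-2,2,4-trimethyl-1,3-dioxolan-4-yl]prop-2-en-1-ol (cis-dioxolane with C6 and C7 as in 1, C8 epimers)
Conditions: CH2=CHMgBr (3 equiv), THF, 0 °C → rt
Reagents that add atoms: none
Why: Grignard addition to the open-chain hydroxy-aldehyde tautomer of the lactol (the first equivalent deprotonates) gives the vinyl carbinol; the new C8 center is uncontrolled and need not be controlled, since it is oxidised in step 11.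

Step 4
Reactants: 5 vinyl carbinol diol
Product: 6 bis-TBS ether of 5 (C8–OTBS and C5–OTBS)
Conditions: TBSOTf (2.5 equiv), 2,6-lutidine, CH2Cl2, −78 → 0 °C
Reagents that add atoms: tert-butyldimethylsilyl trifluoromethanesulfonate, CC(C)(C)[Si](C)(C)OS(=O)(=O)C(F)(F)F
Why: Silylation with a silyl triflate covers both hydroxyls, including the hindered C8 carbinol next to the quaternary C7.

Step 5
Reactants: 6 bis-TBS ether of 5
Product: 7 primary alcohol with C8–OTBS retained (free C5–OH)
Conditions: HF·pyridine, pyridine, THF, 0 °C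
Reagents that add atoms: none
Why: Selective desilylation: buffered HF cleaves the unhindered primary silyl ether far faster than the secondary one flanked by the quaternary C7, so only C5–OH is freed and the C8 oxygen can no longer cyclise onto an activated C5.

Step 6
Reactants: 8 (E)-crotonaldehyde; 9 ethynylmagnesium bromide
Product: 10 (E)-hex-4-en-1-yn-3-ol (racemic)
Conditions: HC≡CMgBr, THF, −78 → 0 °C
Reagents that add atoms: none
Why: 1,2-Addition of an alkynyl Grignard reagent to the enal keeps the E alkene; the racemic carbinol center (C3) is oxidised later.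

Step 7
Reactants: 10 (E)-hex-4-en-1-yn-3-ol
Product: 11 tert-butyldimethyl[(E)-hex-4-en-1-yn-3-yloxy]silane (racemic)
Conditions: TBSCl, imidazole, CH2Cl2, rt
Reagents that add atoms: tert-butyldimethylsilyl chloride, CC(C)(C)[Si](C)(C)Cl
Why: Standard silylation masks the propargylic hydroxyl so that only the alkyne C–H is metalated in step 9.

Step 8
Reactants: 7 primary alcohol with C8–OTBS
Product: 12 C5 primary triflate of 7
Conditions: Tf2O, 2,6-lutidine, CH2Cl2, −78 °C
Reagents that add atoms: trifluoromethanesulfonic anhydride, O=S(=O)(OS(=O)(=O)C(F)(F)F)C(F)(F)F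
Why: Sulfonylation of the primary alcohol gives the triflate, which the β-oxygen stabilises against ionisation; it is used at once without chromatography.

Step 9
Reactants: 11 tert-butyldimethyl[(E)-hex-4-en-1-yn-3-yloxy]silane; 12 C5 primary triflate
Product: 14 enyne bis-TBS ether (complete C1–C3 chain with the propenyl group), via lithium acetylide 13 (not isolated)
Conditions: 11, n-BuLi, THF, −78 °C; then 12, DMPU, −78 → −20 °C
Reagents that add atoms: none
Why: SN2 alkylation of a lithium acetylide by a primary triflate forges C5–C4a, and the low temperature and bulky silyl group keep the C8 silyloxy oxygen from displacing the triflate itself.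

Step 10
Reactants: 14 enyne bis-TBS ether
Product: 15 enyne diol (free C8–OH and C3–OH, acetonide intact)
Conditions: TBAF (4 equiv), THF, rt
Reagents that add atoms: none
Why: Fluoride-mediated desilylation frees both carbinols while the acetonide and the enyne are inert.

Step 11
Reactants: 15 enyne diol
Product: 16 1-[(4R,5R)-2,2,4-trimethyl-5-[(E)-4-oxohept-5-en-2-yn-1-yl]-1,3-dioxolan-4-yl]prop-2-en-1-one (vinyl ketone–ynone precursor)
Conditions: Dess–Martin periodinane (2.5 equiv), CH2Cl2, 0 °C → rt
Reagents that add atoms: none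
Why: Dess–Martin oxidation of the allylic and the propargylic/allylic carbinols unveils both Michael acceptors together and only now, so that no organometallic reagent ever meets an enone, and it erases the two uncontrolled carbinol centers; 16 is used directly.

Step 12
Reactants: 16 vinyl ketone–ynone precursor
Product: 19 bicyclic core as its (6R,7R) cis-diol acetonide, via E-dienone 17 (not isolated), via Z-dienone 18 (not isolated)
Conditions: Pd2(dba)3·CHCl3 (2.5 mol %), P(o-tol)3 (10 mol %), AcOH (1 equiv), degassed PhMe (0.01 M), 40 °C; then hν (365 nm LED), rt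
Reagents that add atoms: none
Why: Proposed new method: zerovalent palladium and AcOH give hydridopalladium acetate, which adds cis across the ynone; only the regioisomer with palladium on C4a can go on (the other reverts), and its alkenyl–palladium bond inserts the tethered vinyl ketone at C8a, after which β-hydride elimination of the C8a hydrogen releases the bis-exocyclic E-dienone 17 and returns the hydride. The closest known reaction type is the palladium hydride cycloisomerisation of 1,7-enynes to 1,2-dialkylidenecyclohexanes, here stretched to an ynone/vinyl ketone pair and continued in the same flask by the dienone-to-2H-pyran photochemistry known from β-ionone. The carbocycle (C4a, C5, C6, C7, C8, C8a) closes 6-exo-trig through C4a–C8a, and the pyran closes through O2–C1 by thermal disrotatory oxa-6π electrocyclisation of Z-dienone 18, which 365 nm light makes from 17. No stereocenter is created, and C6 and C7 are spectators held in the acetonide. The selectivities needed are 6-exo over 7-endo insertion, secured by the four-atom tether and by the cis-dioxolane that keeps both arms on one face, and Z-selective drainage, secured because only 18 can cyclise and the pyran, a doubly vinylogous ester, is the thermodynamic sink. The bulky, weakly nucleophilic P(o-tol)3 and high dilution are chosen to keep phosphine conjugate addition and dimerisation of the exo-methylene ketone in check.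

Step 13
Reactants: 19 bicyclic core acetonide
Product: 20 (6R,7R)-6,7-dihydroxy-7-methyl-3-[(E)-prop-1-enyl]-6,7-dihydro-1H-isochromen-8(5H)-one
Conditions: TFA/H2O (9:1), CH2Cl2, 0 °C
Reagents that add atoms: none
Why: Acid-catalysed ketal hydrolysis should spare the pyran, because a doubly vinylogous ester is poorly basic at carbon and any hydration at C3 is reversible and recloses.

Step 14
Reactants: 20 core diol
Product: 21 C6 O-triethylsilyl ether of 20 (free tertiary C7–OH)
Conditions: TESCl, imidazole, DMF, 0 °C
Reagents that add atoms: chlorotriethylsilane, CC[Si](Cl)(CC)CC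
Why: Silylation distinguishes the secondary C6 hydroxyl from the tertiary, ketone-flanked C7 hydroxyl on steric grounds.

Step 15
Reactants: 22 methyl orsellinate
Product: 23 methyl 2-hydroxy-6-methyl-4-(triisopropylsilyloxy)benzoate
Conditions: TIPSCl, imidazole, DMF, rt
Reagents that add atoms: chlorotriisopropylsilane, CC(C)[Si](Cl)(C(C)C)C(C)C
Why: Regioselective silylation takes the free 4-OH because the 2-OH is locked in a hydrogen bond to the ester carbonyl.

Step 16
Reactants: 23 methyl 2-hydroxy-6-methyl-4-(triisopropylsilyloxy)benzoate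
Product: 24 methyl 2-methoxy-6-methyl-4-(triisopropylsilyloxy)benzoate
Conditions: MeI, K2CO3, acetone, reflux
Reagents that add atoms: iodomethane, CI
Why: Williamson O-methylation of the remaining chelated phenol places the methyl group of the target's 2-methoxy substituent, and the bulky aryl silyl ether tolerates K2CO3 in dry acetone.

Step 17
Reactants: 24 methyl 2-methoxy-6-methyl-4-(triisopropylsilyloxy)benzoate
Product: 25 2-methoxy-6-methyl-4-(triisopropylsilyloxy)benzoic acid
Conditions: LiI, pyridine, reflux; then cold 1 M HCl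
Reagents that add atoms: none
Why: Dealkylative ester cleavage (SN2 attack of iodide on the ester methyl group, alkyl–oxygen fission) suits a di-ortho-substituted benzoate whose carbonyl is shielded from hydroxide, and it leaves the silyl ether in place.

Step 18
Reactants: 25 2-methoxy-6-methyl-4-(triisopropylsilyloxy)benzoic acid
Product: 26 2-methoxy-6-methyl-4-(triisopropylsilyloxy)benzoyl chloride
Conditions: (COCl)2, DMF (cat.), CH2Cl2, 0 °C → rt
Reagents that add atoms: oxalyl chloride, O=C(Cl)C(=O)Cl
Why: Acid chloride formation runs through the chloroiminium salt made from oxalyl chloride and catalytic DMF; the crude chloride is used directly.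

Step 19
Reactants: 21 C6 O-triethylsilyl ether; 26 2-methoxy-6-methyl-4-(triisopropylsilyloxy)benzoyl chloride
Product: 28 bis-silylated target (C6 O-TES; aryl 4-O-TIPS), via aroyl triflate 27 (not isolated)
Conditions: AgOTf (2 equiv), 2,6-di-tert-butyl-4-methylpyridine (3 equiv), 4 Å MS, CH2Cl2, −40 → 0 °C
Reagents that add atoms: none
Why: Silver-promoted chloride abstraction gives the aroyl triflate/acylium ion, whose linear acyl carbon is open to the hindered tertiary C7 hydroxyl (the way mesitoate-type esters are made), while the hindered pyridine buffers TfOH; the C7–O bond is not broken, so configuration is retained.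

Step 20
Reactants: 28 bis-silylated target
Product: 29 CNP0187389.2, (6R,7R)-6-hydroxy-7-methyl-8-oxo-3-[(E)-prop-1-enyl]-5,6,7,8-tetrahydro-1H-isochromen-7-yl 4-hydroxy-2-methoxy-6-methylbenzoate
Conditions: TBAF/AcOH (1:1), THF, 0 °C → rt
Reagents that add atoms: none
Why: Fluoride-mediated global desilylation under acetic acid buffering avoids free alkoxide, so neither migration of the hindered aroyl group to C6–OH nor vinylogous elimination is expected.

Compound list

1 | 2-C-methyl-D-erythrono-1,4-lactone, (3R,4R)-3,4-dihydroxy-3-methyloxolan-2-one | O=C1OC[C@@H](O)[C@@]1(C)O | starting material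
2 | 2,3-O-isopropylidene-2-C-methyl-D-erythrono-1,4-lactone | O=C1OC[C@H]2OC(C)(C)O[C@@]12C | intermediate
3 | 2,3-O-isopropylidene-2-C-methyl-D-erythrofuranose (lactol, anomer mixture) | OC1OC[C@H]2OC(C)(C)O[C@@]12C | intermediate
4 | vinylmagnesium bromide | C=C[Mg]Br | starting material
5 | 1-[5-(hydroxymethyl)-2,2,4-trimethyl-1,3-dioxolan-4-yl]prop-2-en-1-ol, cis-dioxolane from 1, C8 epimers | C=CC(O)[C@]1(C)OC(C)(C)O[C@@H]1CO | intermediate
6 | bis-TBS ether of 5 | C=CC(O[Si](C)(C)C(C)(C)C)[C@]1(C)OC(C)(C)O[C@@H]1CO[Si](C)(C)C(C)(C)C | intermediate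
7 | C8 O-TBS ether of 5 with free primary C5–OH | C=CC(O[Si](C)(C)C(C)(C)C)[C@]1(C)OC(C)(C)O[C@@H]1CO | intermediate
8 | (E)-crotonaldehyde | C/C=C/C=O | starting material
9 | ethynylmagnesium bromide | C#C[Mg]Br | starting material
10 | (E)-hex-4-en-1-yn-3-ol (racemic) | C#CC(O)/C=C/C | intermediate
11 | tert-butyldimethyl[(E)-hex-4-en-1-yn-3-yloxy]silane (racemic) | C#CC(O[Si](C)(C)C(C)(C)C)/C=C/C | intermediate
12 | C5 triflate of 7 | C=CC(O[Si](C)(C)C(C)(C)C)[C@]1(C)OC(C)(C)O[C@@H]1COS(=O)(=O)C(F)(F)F | intermediate
13 | lithium acetylide of 11 | [Li]C#CC(O[Si](C)(C)C(C)(C)C)/C=C/C | intermediate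
14 | enyne bis-TBS ether (C8–OTBS, C3–OTBS, acetonide, E-propenyl) | C=CC(O[Si](C)(C)C(C)(C)C)[C@]1(C)OC(C)(C)O[C@@H]1CC#CC(O[Si](C)(C)C(C)(C)C)/C=C/C | intermediate
15 | enyne diol (C8–OH, C3–OH, acetonide) | C=CC(O)[C@]1(C)OC(C)(C)O[C@@H]1CC#CC(O)/C=C/C | intermediate
16 | 1-[(4R,5R)-2,2,4-trimethyl-5-[(E)-4-oxohept-5-en-2-yn-1-yl]-1,3-dioxolan-4-yl]prop-2-en-1-one | C=CC(=O)[C@]1(C)OC(C)(C)O[C@@H]1CC#CC(=O)/C=C/C | intermediate
17 | E-dienone: acetonide-fused 2-methylenecyclohexanone with (E)-configured C4a=C4 (acyl group cis to C5) | C=C1C(=O)[C@]2(C)OC(C)(C)O[C@@H]2C/C1=C\C(=O)/C=C/C | intermediate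
18 | Z-dienone: C4a=C4 isomer of 17 (acyl group cis to C8a) | C=C1C(=O)[C@]2(C)OC(C)(C)O[C@@H]2C/C1=C/C(=O)/C=C/C | intermediate
19 | (6R,7R)-6,7-O-isopropylidene acetonide of 20 (bicyclic core) | C/C=C/C1=CC2=C(CO1)C(=O)[C@]3(C)OC(C)(C)O[C@@H]3C2 | intermediate
20 | (6R,7R)-6,7-dihydroxy-7-methyl-3-[(E)-prop-1-enyl]-6,7-dihydro-1H-isochromen-8(5H)-one | C/C=C/C1=CC2=C(CO1)C(=O)[C@](C)(O)[C@H](O)C2 | intermediate
21 | (6R,7R)-7-hydroxy-7-methyl-3-[(E)-prop-1-enyl]-6-(triethylsilyloxy)-6,7-dihydro-1H-isochromen-8(5H)-one | C/C=C/C1=CC2=C(CO1)C(=O)[C@](C)(O)[C@H](O[Si](CC)(CC)CC)C2 | intermediate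
22 | methyl orsellinate (methyl 2,4-dihydroxy-6-methylbenzoate) | COC(=O)c1c(C)cc(O)cc1O | starting material
23 | methyl 2-hydroxy-6-methyl-4-(triisopropylsilyloxy)benzoate | COC(=O)c1c(C)cc(O[Si](C(C)C)(C(C)C)C(C)C)cc1O | intermediate
24 | methyl 2-methoxy-6-methyl-4-(triisopropylsilyloxy)benzoate | COC(=O)c1c(C)cc(O[Si](C(C)C)(C(C)C)C(C)C)cc1OC | intermediate
25 | 2-methoxy-6-methyl-4-(triisopropylsilyloxy)benzoic acid | OC(=O)c1c(C)cc(O[Si](C(C)C)(C(C)C)C(C)C)cc1OC | intermediate
26 | 2-methoxy-6-methyl-4-(triisopropylsilyloxy)benzoyl chloride | ClC(=O)c1c(C)cc(O[Si](C(C)C)(C(C)C)C(C)C)cc1OC | intermediate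
27 | 2-methoxy-6-methyl-4-(triisopropylsilyloxy)benzoyl trifluoromethanesulfonate | O=C(OS(=O)(=O)C(F)(F)F)c1c(C)cc(O[Si](C(C)C)(C(C)C)C(C)C)cc1OC | intermediate
28 | (6R,7R)-7-methyl-8-oxo-3-[(E)-prop-1-enyl]-6-(triethylsilyloxy)-5,6,7,8-tetrahydro-1H-isochromen-7-yl 2-methoxy-6-methyl-4-(triisopropylsilyloxy)benzoate | C/C=C/C1=CC2=C(CO1)C(=O)[C@](C)(OC(=O)c1c(C)cc(O[Si](C(C)C)(C(C)C)C(C)C)cc1OC)[C@H](O[Si](CC)(CC)CC)C2 | intermediate
29 | CNP0187389.2, (6R,7R)-6-hydroxy-7-methyl-8-oxo-3-[(E)-prop-1-enyl]-5,6,7,8-tetrahydro-1H-isochromen-7-yl 4-hydroxy-2-methoxy-6-methylbenzoate | C/C=C/C1=CC2=C(CO1)C(=O)[C@](C)(OC(=O)c1c(C)cc(O)cc1OC)[C@H](O)C2 | target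

Total step count: 20. Longest linear sequence: 14 steps (steps 1–5, 8–14, 19, 20, from lactone 1).

Steps most likely to fail

Step 12. The alkenylpalladium may fail to insert into the electron-poor vinyl ketone in the 6-exo sense: 7-endo, Michael-type insertion, hydropalladation with the unproductive regiochemistry, isomerisation of the ynone, or oligomerisation of the vinyl ketone and of the exo-methylene dienone may win. Irradiation in the presence of the catalyst residues may also scramble the propenyl geometry. The fallback closes the ring before the carbonyl groups exist and sets out from 14, an unactivated 1,7-enyne of the class for which the palladium hydride cycloisomerisation is established. Treatment of 14 with Pd2(dba)3·CHCl3, P(o-tol)3 and AcOH in toluene should give the bis-exocyclic diene bis-silyl ether F1. TBAF then gives the diene diol F2, and Dess–Martin periodinane oxidises both allylic carbinols to E-dienone 17, now isolated and kept cold and dilute. A catalytic amount of iodine in CH2Cl2 under ambient light equilibrates the C4a=C4 geometry under thermodynamic control, which also keeps the propenyl group E. Z-dienone 18 closes, and the route is rejoined at 19.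

Step 19. Acyl transfer to the tertiary, ketone-flanked C7 hydroxyl may be too slow. The acylium ion would then be consumed by acylative cleavage of the neighbouring silyl ether or by C-acylation at the nucleophilic C4 of the dienol ether. The fallback reverses the activation and sets out from 21, whose sodium alkoxide opens a benzodioxinone acyl donor, a known way to salicylate esters. Orsellinic acid (purchased, Cc1cc(O)cc(O)c1C(=O)O) with acetone, TFAA and TFA gives 7-hydroxy-2,2,5-trimethyl-4H-1,3-benzodioxin-4-one F3, and TIPSCl/imidazole gives 2,2,5-trimethyl-7-(triisopropylsilyloxy)-4H-1,3-benzodioxin-4-one F4. Alcohol 21 is deprotonated with NaN(SiMe3)2 in THF at −78 °C and added to F4, which should give, with loss of acetone, the C7 2-hydroxy-6-methyl-4-(triisopropylsilyloxy)benzoate of 21 F5. Mitsunobu methylation (MeOH, PPh3, DIAD) of its chelated phenol returns to the route at 28.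

Step 17. Demethylation of the di-ortho-substituted ester needs prolonged heating, during which the aryl silyl ether may be lost, the ortho-methoxy group may be cleaved instead, or the electron-rich acid may decarboxylate. The fallback replaces dealkylation by a redox detour and sets out from 24. Reduction with i-Bu2AlH (CH2Cl2, −78 → 0 °C) gives [2-methoxy-6-methyl-4-(triisopropylsilyloxy)phenyl]methanol F6, and MnO2 gives 2-methoxy-6-methyl-4-(triisopropylsilyloxy)benzaldehyde F7. Pinnick oxidation (NaClO2, NaH2PO4, 2-methyl-2-butene, t-BuOH/H2O) then rejoins the route at acid 25.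

Further compounds

F1 | step 12 | bis-exocyclic diene bis-TBS ether, (E)-C4a=C4, acetonide | C=C1C(O[Si](C)(C)C(C)(C)C)[C@]2(C)OC(C)(C)O[C@@H]2C/C1=C\C(O[Si](C)(C)C(C)(C)C)/C=C/C
F2 | step 12 | bis-exocyclic diene diol, (E)-C4a=C4, acetonide | C=C1C(O)[C@]2(C)OC(C)(C)O[C@@H]2C/C1=C\C(O)/C=C/C
F3 | step 19 | 7-hydroxy-2,2,5-trimethyl-4H-1,3-benzodioxin-4-one | Cc1cc(O)cc2OC(C)(C)OC(=O)c12
F4 | step 19 | 2,2,5-trimethyl-7-(triisopropylsilyloxy)-4H-1,3-benzodioxin-4-one | Cc1cc(O[Si](C(C)C)(C(C)C)C(C)C)cc2OC(C)(C)OC(=O)c12
F5 | step 19 | C7 2-hydroxy-6-methyl-4-(triisopropylsilyloxy)benzoate of 21 | C/C=C/C1=CC2=C(CO1)C(=O)[C@](C)(OC(=O)c1c(C)cc(O[Si](C(C)C)(C(C)C)C(C)C)cc1O)[C@H](O[Si](CC)(CC)CC)C2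
F6 | step 17 | [2-methoxy-6-methyl-4-(triisopropylsilyloxy)phenyl]methanol | OCc1c(C)cc(O[Si](C(C)C)(C(C)C)C(C)C)cc1OC
F7 | step 17 | 2-methoxy-6-methyl-4-(triisopropylsilyloxy)benzaldehyde | O=Cc1c(C)cc(O[Si](C(C)C)(C(C)C)C(C)C)cc1OC
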